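The ten-membered ring is opened at C6–C7, to be closed late by a chromium-mediated allylation. The resulting chain is cut at C9–C10 and C1=C10. The plan rests on C10: it is bonded to the ester carbon C14, to C9H2 (whose neighbour C8 bears oxygen) and doubly to C1. O8, C8, C9, C10 and C14 therefore form a hidden five-membered α-alkylidene lactone ring. One flask joins a phosphonoacetate (C10, C14), a glycidyl ether (C7–C9) and an aldehyde (C1–C6, C15) by epoxide opening, lactonisation and olefination. The aldehyde brings C4 as a set stereocentre, O15 as a silyl ether and C6 as an open dimethyl acetal.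

Key step: step 9

Remarks
- **Numbering (assumption):** germacrane numbering is used. The ring is C1–C10, the lactone carbons are C11–C13, the ester carbon is C14, the hydroxymethyl carbon is C15, and On is the oxygen on Cn.
- **Stereochemical check of the target:**
  - The configuration is 4S,6R,7S,8R.
  - C1=C10 is E by CIP (C2 trans to C14), which means cis inside the ring.
  - The lactone is trans-fused.
  - O8 and C11 lie on the same ring face.
- **Design of the aldehyde:** O15 and C6 are masked separately. A five-membered O15–C6 cyclic acetal was rejected for three reasons.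
  - When it is made from a C1/C6 dialdehyde, the six-membered O15–C1 acetal competes.
  - On release it gives a lactol, not a free aldehyde, for the ring closure.
  - It uncovers the primary C15 hydroxyl before the secondary C8 hydroxyl is acylated.
- **Timing of the isobutyrate:** it is put on after ring closure.
  - A C8 ester would migrate to a free C7 hydroxyl.
  - It would also be a leaving group for 1,4-elimination from the allylchromium.

Step 1
Reactants: 1 (S)-glycidol; 2 4-methoxybenzyl chloride
Product: 3 (R)-4-methoxybenzyl glycidyl ether (C7–C9)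
Conditions: NaH, Bu4NI (cat.), DMF, 0 °C to rt
Reagents that add atoms: none
Why: Williamson ether synthesis on the primary alkoxide; the Payne shift of glycidol is degenerate and returns the same enantiomer, so C8 is unchanged and only the CIP label goes from S to R.

Step 2
Reactants: 4 methyl 4,4-dimethoxybutanoate
Product: 5 4,4-dimethoxybutanoic acid
Conditions: NaOH, MeOH/H2O, rt; KHSO4 to pH 4, 0 °C
Reagents that add atoms: sodium hydroxide [Na+].[OH-]
Why: Ester saponification leaves the acetal untouched in base, and the cold, mild acidification frees the acid without acetal loss.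

Step 3
Reactants: 5 4,4-dimethoxybutanoic acid; 6 (S)-4-benzyl-1,3-oxazolidin-2-one
Product: 8 (4S)-4-benzyl-3-(4,4-dimethoxybutanoyl)-1,3-oxazolidin-2-one, via mixed pivalic anhydride 7 (not isolated)
Conditions: t-BuCOCl, Et3N, THF, −20 °C; then LiCl, 6, −20 °C to rt
Reagents that add atoms: none
Why: Mixed-anhydride N-acylation of the oxazolidinone (LiCl/Et3N variant) avoids an acid chloride, which the acetal would not tolerate.

Step 4
Reactants: 8 N-acyl oxazolidinone; 9 allyl iodide
Product: 10 (4S)-4-benzyl-3-[(2S)-2-(2,2-dimethoxyethyl)pent-4-enoyl]-1,3-oxazolidin-2-one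
Conditions: NaN(SiMe3)2, THF, −78 °C; then 9, −78 to −40 °C
Reagents that add atoms: none
Why: Evans asymmetric alkylation, in which the chelated Z sodium enolate is allylated on the face away from the benzyl group; this sets C4 in the configuration of the target (allyl = C3–C1).

Step 5
Reactants: 10 allylated imide
Product: 11 (2S)-2-(2,2-dimethoxyethyl)pent-4-en-1-ol
Conditions: LiBH4, MeOH (1.5 equiv), THF, 0 °C
Reagents that add atoms: none
Why: Reductive cleavage of the N-acyl oxazolidinone gives the C15 alcohol and returns the auxiliary without touching C4, the alkene or the acetal.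

Step 6
Reactants: 11 C15 alcohol
Product: 12 tert-butyl{[(2S)-2-(2,2-dimethoxyethyl)pent-4-en-1-yl]oxy}diphenylsilane
Conditions: t-BuPh2SiCl, imidazole, CH2Cl2, rt
Reagents that add atoms: tert-butyl(chloro)diphenylsilane CC(C)(C)[Si](Cl)(c1ccccc1)c1ccccc1
Why: Standard silylation; the diphenyl-tert-butylsilyl ether outlasts base, aqueous acid and the later selective removal of a tert-butyldimethylsilyl group.

Step 7
Reactants: 12 silyl ether alkene
Product: 14 (4S)-4-{[(tert-butyldiphenylsilyl)oxy]methyl}-6,6-dimethoxyhexan-1-ol, via B-alkyl borane 13 (not isolated)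
Conditions: 9-BBN, THF, 0 °C to rt; then NaOH, H2O2, 0 °C
Reagents that add atoms: hydrogen peroxide OO
Why: Anti-Markovnikov hydroboration–oxidation, in which the bulky borane places boron and then oxygen on the terminal carbon C1.

Step 8
Reactants: 14 C1 alcohol
Product: 15 (4S)-4-{[(tert-butyldiphenylsilyl)oxy]methyl}-6,6-dimethoxyhexanal (C1 aldehyde with C1–C6 and C15)
Conditions: TEMPO (2,2,6,6-tetramethylpiperidin-1-oxyl, cat.), PhI(OAc)2, CH2Cl2, rt
Reagents that add atoms: none
Why: Oxoammonium-catalysed oxidation stops at the aldehyde and is mild enough for the acetal and the silyl ether.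

Step 9
Reactants: 16 trimethyl phosphonoacetate; 3 (R)-4-methoxybenzyl glycidyl ether; 15 C1 aldehyde
Product: 18 (3E,5R)-3-[(4S)-4-{[(tert-butyldiphenylsilyl)oxy]methyl}-6,6-dimethoxyhexylidene]-5-{[(4-methoxybenzyl)oxy]methyl}dihydrofuran-2(3H)-one, via phosphono lactone sodium salt 17 (not isolated)
Conditions: 16 (1.2 equiv), NaH (1.2 equiv), THF, 0 °C to rt; 3 (1.3 equiv), 65 °C; then 15 (1.0 equiv), 0 °C to rt
Reagents that add atoms: none
Why: Deprotonated 16 attacks the less substituted epoxide carbon of 3 in an SN2 opening (new C9–C10 bond), the C8 oxide so released adds to the neighbouring methyl ester and ejects methoxide (5-exo-trig closure of the O8–C14 lactone ring), that methoxide removes the doubly activated C10 proton to give anion 17, and 17 adds to aldehyde 15 and loses dimethyl phosphate (new C1=C10 bond). The closest known reaction type is the one-pot preparation of α-alkylidene-γ-butyrolactones from a phosphonoacetate anion, a terminal epoxide and an aldehyde, that is, epoxide alkylation and lactonisation followed by Horner–Wadsworth–Emmons olefination. No stereocentre is created: C8 keeps the glycidyl configuration because its C–O bond is never broken, and C4 is remote from every reacting centre. Three selectivities are needed, namely terminal attack on the epoxide (secured by its free CH2 end), acyl rather than phosphoryl capture of the alkoxide (secured by the reactive methyl ester, by the downhill deprotonation to 17 and by a bath at or below 65 °C, well under the temperatures at which phosphoryl transfer leads on to cyclopropanes), and E geometry with C2 trans to C14. The geometry should follow from reversible addition of the stabilised lactone phosphonate in the presence of the liberated methanol, which drains through the less crowded oxaphosphetane, and any Z isomer would be removed by chromatography.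

Step 10
Reactants: 18 alkylidene lactone
Product: 20 methyl (2E,6S)-6-{[(tert-butyldiphenylsilyl)oxy]methyl}-2-{(2R)-2-hydroxy-3-[(4-methoxybenzyl)oxy]propyl}-8,8-dimethoxyoct-2-enoate, via lithium carboxylate 19 (not isolated)
Conditions: LiOH, THF/H2O, rt; evaporate to dryness; MeI, DMF, 0 °C to rt
Reagents that add atoms: lithium hydroxide [Li+].[OH-]; iodomethane CI
Why: Saponification cleaves the acyl–O8 bond with C8 retained, and SN2 methylation of the carboxylate builds the C14 methyl ester in a medium without acid or free base (excess MeI also destroys residual hydroxide), so the γ-hydroxy ester should not close again.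

Step 11
Reactants: 20 C8 hydroxy ester (used crude, at once)
Product: 21 C8 tert-butyldimethylsilyl ether of 20
Conditions: t-BuMe2SiCl, imidazole, DMF, rt
Reagents that add atoms: tert-butyl(chloro)dimethylsilane CC(C)(C)[Si](C)(C)Cl
Why: Silylation of O8 blocks relactonisation for good, and the chloride/imidazole protocol is chosen because silyl triflate/lutidine mixtures attack acetals.

Step 12
Reactants: 21 fully protected ester
Product: 22 C7 primary alcohol (O7 free; O8 TBS; O15 TBDPS; C6 acetal)
Conditions: DDQ, CH2Cl2/pH 7 buffer, 0 °C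
Reagents that add atoms: none
Why: Oxidative cleavage of the 4-methoxybenzyl ether in a buffered two-phase medium spares silyl ethers, acetal and enoate; 22 is carried on without delay so that O7 cannot reach C14.

Step 13
Reactants: 22 C7 alcohol
Product: 23 C7 aldehyde ((8R)-α-silyloxy aldehyde)
Conditions: TEMPO (cat.), PhI(OAc)2, CH2Cl2, rt
Reagents that add atoms: none
Why: Oxoammonium-catalysed oxidation works without base, so the α-silyloxy aldehyde should keep its C8 configuration.

Step 14
Reactants: 23 C7 aldehyde; 24 methyl acrylate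
Product: 25 Baylis–Hillman adduct (C7 now CH(OH) bonded to C11 of a C(=CH2)CO2Me unit; both C7 epimers)
Conditions: 24 (excess), 1,4-diazabicyclo[2.2.2]octane, MeOH, rt
Reagents that add atoms: none
Why: Morita–Baylis–Hillman reaction, for which α-oxygenated aldehydes are good acceptors; the trisubstituted C1=C10 enoate does not engage the amine, all esters are methyl esters so methanol is harmless, and the new C7 carbinol centre is erased in step 15.

Step 15
Reactants: 25 Baylis–Hillman adduct
Product: 26 (Z)-2-(bromomethyl)enoate (C8–C7H=C11(C13H2Br)CO2Me with C8 cis to CH2Br)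
Conditions: NBS, Me2S, CH2Cl2, 0 °C to rt
Reagents that add atoms: N-bromosuccinimide O=C1CCC(=O)N1Br
Why: SN2′ bromination of the alcohol through its alkoxysulfonium salt moves the alkene into conjugation and gives the Z allylic bromide under nearly neutral conditions that spare acetal and silyl ethers.

Step 16
Reactants: 26 bromide acetal
Product: 27 bromo aldehyde (C6 aldehyde free)
Conditions: CF3CO2H/H2O, CH2Cl2, 0 °C
Reagents that add atoms: water O
Why: Acid hydrolysis of an acyclic dimethyl acetal is much faster at 0 °C than loss of a secondary TBS or a primary TBDPS ether, and the electron-poor allylic bromide does not ionise.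

Step 17
Reactants: 27 bromo aldehyde
Product: 29 ten-membered trans-fused α-methylene-γ-lactone (4S,6R,7S,8R; O8 TBS; O15 TBDPS; C14 methyl ester), via macrocyclic hydroxy ester 28 (not isolated)
Conditions: CrCl2 (10 equiv), 4 Å sieves, THF/DMF, rt, slow addition of 27 (final 2 mM); work-up, then pyridinium p-toluenesulfonate (cat.), CH2Cl2, rt
Reagents that add atoms: none
Why: Intramolecular Nozaki–Hiyama–Kishi allylation, in which the allylchromium (trivalent chromium) adds through C7 to the C6 aldehyde in a Zimmerman–Traxler chair with C5 and C8 equatorial (anti adduct, hence the trans lactone once O6 closes on the C12 ester), while allylic 1,3-strain keeps H8 in the alkene plane and the ring tether holds C9 anti to the forming bond, so that C8 should impose 7S and 6R.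

Step 18
Reactants: 29 bis-silyl macrocycle
Product: 30 C8 alcohol (O15 TBDPS kept)
Conditions: 48% aq. HF, MeCN, 0 °C
Reagents that add atoms: none
Why: Acidic fluoride desilylation removes the TBS ether much faster than the acid-stable TBDPS ether, and the cold acidic medium avoids base-induced acyl shifts of O8 towards C12 or C14.

Step 19
Reactants: 30 C8 alcohol; 31 isobutyric anhydride
Product: 32 C8 isobutyrate (O15 TBDPS)
Conditions: 31, 4-(dimethylamino)pyridine (cat.), pyridine, CH2Cl2, 0 °C to rt
Reagents that add atoms: none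
Why: Nucleophile-catalysed acylation of the only free hydroxyl, under conditions routinely tolerated by α-methylene lactones.

Step 20
Reactants: 32 silyl-protected target
Product: 33 target CNP0251148.1
Conditions: HF·pyridine, THF, 0 °C to rt
Reagents that add atoms: none
Why: Fluoride-mediated desilylation in a weakly acidic medium frees O15 without the Michael addition, ester cleavage or acyl shift that basic fluoride could cause.

Compound list
1 | (S)-glycidol | OC[C@H]1CO1 | starting material
2 | 4-methoxybenzyl chloride | COc1ccc(CCl)cc1 | starting material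
3 | (R)-4-methoxybenzyl glycidyl ether | C1O[C@H]1COCc2ccc(OC)cc2 | intermediate
4 | methyl 4,4-dimethoxybutanoate | COC(=O)CCC(OC)OC | starting material
5 | 4,4-dimethoxybutanoic acid | OC(=O)CCC(OC)OC | intermediate
6 | (S)-4-benzyl-1,3-oxazolidin-2-one | O=C1N[C@@H](Cc2ccccc2)CO1 | starting material
7 | 4,4-dimethoxybutanoic pivalic anhydride (not isolated) | COC(OC)CCC(=O)OC(=O)C(C)(C)C | intermediate
8 | (4S)-4-benzyl-3-(4,4-dimethoxybutanoyl)-1,3-oxazolidin-2-one | COC(OC)CCC(=O)N1[C@@H](Cc2ccccc2)COC1=O | intermediate
9 | allyl iodide | C=CCI | starting material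
10 | (4S)-4-benzyl-3-[(2S)-2-(2,2-dimethoxyethyl)pent-4-enoyl]-1,3-oxazolidin-2-one | C=CC[C@@H](CC(OC)OC)C(=O)N1[C@@H](Cc2ccccc2)COC1=O | intermediate
11 | (2S)-2-(2,2-dimethoxyethyl)pent-4-en-1-ol | C=CC[C@@H](CC(OC)OC)CO | intermediate
12 | tert-butyl{[(2S)-2-(2,2-dimethoxyethyl)pent-4-en-1-yl]oxy}diphenylsilane | C=CC[C@@H](CC(OC)OC)CO[Si](c1ccccc1)(c1ccccc1)C(C)(C)C | intermediate
13 | 9-[(4S)-4-{[(tert-butyldiphenylsilyl)oxy]methyl}-6,6-dimethoxyhexyl]-9-borabicyclo[3.3.1]nonane (not isolated) | C1CC2CCCC(C1)B2CCC[C@@H](CC(OC)OC)CO[Si](c1ccccc1)(c1ccccc1)C(C)(C)C | intermediate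
14 | (4S)-4-{[(tert-butyldiphenylsilyl)oxy]methyl}-6,6-dimethoxyhexan-1-ol | OCCC[C@@H](CC(OC)OC)CO[Si](c1ccccc1)(c1ccccc1)C(C)(C)C | intermediate
15 | (4S)-4-{[(tert-butyldiphenylsilyl)oxy]methyl}-6,6-dimethoxyhexanal | O=CCC[C@@H](CC(OC)OC)CO[Si](c1ccccc1)(c1ccccc1)C(C)(C)C | intermediate
16 | trimethyl phosphonoacetate | COC(=O)CP(=O)(OC)OC | starting material
17 | sodium salt of dimethyl [(5R)-5-{[(4-methoxybenzyl)oxy]methyl}-2-oxotetrahydrofuran-3-yl]phosphonate (not isolated) | [Na+].O=C1O[C@@H](COCc2ccc(OC)cc2)C[C-]1P(=O)(OC)OC | intermediate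
18 | (3E,5R)-3-[(4S)-4-{[(tert-butyldiphenylsilyl)oxy]methyl}-6,6-dimethoxyhexylidene]-5-{[(4-methoxybenzyl)oxy]methyl}dihydrofuran-2(3H)-one | O=C1O[C@@H](COCc2ccc(OC)cc2)C/C1=C\CC[C@@H](CC(OC)OC)CO[Si](c1ccccc1)(c1ccccc1)C(C)(C)C | intermediate
19 | lithium salt of the acid of 20 (not isolated) | [Li+].[O-]C(=O)/C(C[C@@H](O)COCc1ccc(OC)cc1)=C/CC[C@@H](CC(OC)OC)CO[Si](c1ccccc1)(c1ccccc1)C(C)(C)C | intermediate
20 | methyl (2E,6S)-6-{[(tert-butyldiphenylsilyl)oxy]methyl}-2-{(2R)-2-hydroxy-3-[(4-methoxybenzyl)oxy]propyl}-8,8-dimethoxyoct-2-enoate | COC(=O)/C(C[C@@H](O)COCc1ccc(OC)cc1)=C/CC[C@@H](CC(OC)OC)CO[Si](c1ccccc1)(c1ccccc1)C(C)(C)C | intermediate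
21 | methyl (2E,6S)-2-{(2R)-2-[(tert-butyldimethylsilyl)oxy]-3-[(4-methoxybenzyl)oxy]propyl}-6-{[(tert-butyldiphenylsilyl)oxy]methyl}-8,8-dimethoxyoct-2-enoate | COC(=O)/C(C[C@@H](O[Si](C)(C)C(C)(C)C)COCc1ccc(OC)cc1)=C/CC[C@@H](CC(OC)OC)CO[Si](c1ccccc1)(c1ccccc1)C(C)(C)C | intermediate
22 | methyl (2E,6S)-2-{(2R)-2-[(tert-butyldimethylsilyl)oxy]-3-hydroxypropyl}-6-{[(tert-butyldiphenylsilyl)oxy]methyl}-8,8-dimethoxyoct-2-enoate | COC(=O)/C(C[C@@H](O[Si](C)(C)C(C)(C)C)CO)=C/CC[C@@H](CC(OC)OC)CO[Si](c1ccccc1)(c1ccccc1)C(C)(C)C | intermediate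
23 | methyl (2E,6S)-2-{(2R)-2-[(tert-butyldimethylsilyl)oxy]-3-oxopropyl}-6-{[(tert-butyldiphenylsilyl)oxy]methyl}-8,8-dimethoxyoct-2-enoate | COC(=O)/C(C[C@@H](O[Si](C)(C)C(C)(C)C)C=O)=C/CC[C@@H](CC(OC)OC)CO[Si](c1ccccc1)(c1ccccc1)C(C)(C)C | intermediate
24 | methyl acrylate | C=CC(=O)OC | starting material
25 | Baylis–Hillman adduct of 23 (C7 carbinol, both epimers; 8R, 4S) | COC(=O)/C(C[C@@H](O[Si](C)(C)C(C)(C)C)C(O)C(=C)C(=O)OC)=C/CC[C@@H](CC(OC)OC)CO[Si](c1ccccc1)(c1ccccc1)C(C)(C)C | intermediate
26 | (Z)-2-(bromomethyl)enoate with C6 dimethyl acetal (8R, 4S, C1=C10 E) | COC(=O)/C(C[C@@H](O[Si](C)(C)C(C)(C)C)/C=C(\CBr)C(=O)OC)=C/CC[C@@H](CC(OC)OC)CO[Si](c1ccccc1)(c1ccccc1)C(C)(C)C | intermediate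
27 | (Z)-2-(bromomethyl)enoate with free C6 aldehyde | COC(=O)/C(C[C@@H](O[Si](C)(C)C(C)(C)C)/C=C(\CBr)C(=O)OC)=C/CC[C@@H](CC=O)CO[Si](c1ccccc1)(c1ccccc1)C(C)(C)C | intermediate
28 | ten-membered carbocycle with C6 hydroxyl and C7 2-(methoxycarbonyl)vinyl branch (4S,6R,7S,8R; not isolated) | O[C@@H]1C[C@@H](CO[Si](c2ccccc2)(c2ccccc2)C(C)(C)C)CC/C=C(/C(=O)OC)C[C@@H](O[Si](C)(C)C(C)(C)C)[C@H]1C(=C)C(=O)OC | intermediate
29 | 6,12-lactone with O8 TBS and O15 TBDPS (4S,6R,7S,8R) | C=C1C(=O)O[C@@H]2C[C@@H](CO[Si](c3ccccc3)(c3ccccc3)C(C)(C)C)CC/C=C(/C(=O)OC)C[C@@H](O[Si](C)(C)C(C)(C)C)[C@@H]12 | intermediate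
30 | 6,12-lactone with free C8 hydroxyl and O15 TBDPS (geometry as in 29; C7 reads R by CIP only because O8 now bears H) | C=C1C(=O)O[C@@H]2C[C@@H](CO[Si](c3ccccc3)(c3ccccc3)C(C)(C)C)CC/C=C(/C(=O)OC)C[C@@H](O)[C@@H]12 | intermediate
31 | isobutyric anhydride | CC(C)C(=O)OC(=O)C(C)C | starting material
32 | C8 isobutyrate with O15 TBDPS (4S,6R,7S,8R) | C=C1C(=O)O[C@@H]2C[C@@H](CO[Si](c3ccccc3)(c3ccccc3)C(C)(C)C)CC/C=C(/C(=O)OC)C[C@@H](OC(=O)C(C)C)[C@@H]12 | intermediate
33 | CNP0251148.1 (4S,6R,7S,8R; C1=C10 E) | C=C1C(=O)O[C@@H]2C[C@@H](CO)CC/C=C(/C(=O)OC)C[C@@H](OC(=O)C(C)C)[C@@H]12 | target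

Total step count: 20. Longest linear sequence: 19 steps (4 to 33, steps 2–20). Step 1 is the only step off this line.

Steps most likely to fail

**Step 17.** Several things could go wrong here.
- Ring closure may lose to intermolecular coupling, to protonation of the allylchromium or to 1,4-elimination of the C8 silyloxide.
- The chair may be entered with C8 axial, which gives the cis lactone, or from the other alkene face.
- The cis arrangement of C2 and C9 on C1=C10 shortens the end-to-end distance, but it does not remove these risks.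

The fallback replaces the stoichiometric allylchromium by an allylzinc that is generated catalytically and kept at a very low stationary concentration. It sets out from 25. Acetylation (Ac2O, pyridine) would give the allylic acetate F5. Acetal hydrolysis as in step 16 would give the acetoxy aldehyde F6. Pd(PPh3)4 (zerovalent palladium, catalytic) with Et2Zn in THF under high dilution would ionise the acetate and transmetalate the π-allyl complex. This umpolung allylation would close the C6–C7 bond, and the fallback comes back to the route at 29.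

**Step 9.** Epoxide opening by the stabilised anion may be slow. Part of the C8 alkoxide may be lost to phosphoryl transfer. The olefination may also give too much of the Z alkene.

The fallback builds the same lactone by aldol condensation, without a phosphonate. It sets out from 3.
- Dimethyl malonate/NaOMe (MeOH, reflux) would give the α-carbomethoxy lactone F1.
- Krapcho demethoxycarbonylation (LiCl, wet DMSO, heat) would give the plain lactone F2.
- LiN(iPr)2 (THF, −78 °C) followed by aldehyde 15 would give the aldol adduct F3.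
- MsCl/Et3N would give the mesylate F4.
- DBU would induce an E1cB elimination, which favours the E alkylidene lactone.

The fallback comes back to the route at 18.

**Step 14.** Addition to the hindered α-silyloxy aldehyde may be slow. During a long exposure to the amine, enolisation could erode C8.

The fallback replaces nucleophilic catalysis by a preformed vinylmetal (vinylalumination). Methyl propiolate would be hydroaluminated with iBu2AlH in the presence of N-methylmorpholine N-oxide (THF, 0 °C). This would give [1-(methoxycarbonyl)vinyl]diisobutylaluminium F7. F7 adds to the aldehyde within hours and without an amine base. The fallback sets out from 23 and comes back to the route at 25.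

Further compounds
F1 | step 9 | methyl (5R)-5-{[(4-methoxybenzyl)oxy]methyl}-2-oxotetrahydrofuran-3-carboxylate | O=C1O[C@@H](COCc2ccc(OC)cc2)CC1C(=O)OC
F2 | step 9 | (5R)-5-{[(4-methoxybenzyl)oxy]methyl}dihydrofuran-2(3H)-one | O=C1O[C@@H](COCc2ccc(OC)cc2)CC1
F3 | step 9 | aldol adduct of F2 and 15 (C1 carbinol and C10 as mixtures) | O=C1O[C@@H](COCc2ccc(OC)cc2)CC1C(O)CC[C@@H](CC(OC)OC)CO[Si](c1ccccc1)(c1ccccc1)C(C)(C)C
F4 | step 9 | C1 mesylate of F3 | O=C1O[C@@H](COCc2ccc(OC)cc2)CC1C(OS(C)(=O)=O)CC[C@@H](CC(OC)OC)CO[Si](c1ccccc1)(c1ccccc1)C(C)(C)C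
F5 | step 17 | C7 acetate of 25 | COC(=O)/C(C[C@@H](O[Si](C)(C)C(C)(C)C)C(OC(C)=O)C(=C)C(=O)OC)=C/CC[C@@H](CC(OC)OC)CO[Si](c1ccccc1)(c1ccccc1)C(C)(C)C
F6 | step 17 | C7 acetate with free C6 aldehyde | COC(=O)/C(C[C@@H](O[Si](C)(C)C(C)(C)C)C(OC(C)=O)C(=C)C(=O)OC)=C/CC[C@@H](CC=O)CO[Si](c1ccccc1)(c1ccccc1)C(C)(C)C
F7 | step 14 | [1-(methoxycarbonyl)vinyl]diisobutylaluminium | C=C(C(=O)OC)[Al](CC(C)C)CC(C)C
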